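The lactone oxygen on C6 and the hydroxyl on C15 flank the C4=C5 alkene of the ten-membered ring, a 2-ene-1,4-dioxygen motif that maps onto a conjugated diene. The route therefore ends with a palladium-catalysed oxidative 1,4-oxylactonisation: the acrylic acid on C7 of a cyclodecatriene (exocyclic C4=C15 conjugated with cis C5=C6) adds to C6, which closes the γ-lactone, sets C6, fixes the C4=C5 geometry and oxygenates C15 in one operation. The macrocycle comes from diene–ene ring-closing metathesis after an indium Barbier union that sets C7 and C8 under control of a Sharpless-derived C9 methoxy centre. Germacrane numbering: ring C1–C10, lactone carbons C11–C13, C14 formyl, C15 hydroxymethyl.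

Key step: step 19

Step 1
Reactants: 1 myrcene (7-methyl-3-methylideneocta-1,6-diene)
Product: 2 2,2-dimethyl-3-(3-methylidenepent-4-en-1-yl)oxirane (6,7-epoxymyrcene; racemic)
Conditions: mCPBA (1.0 equiv), NaHCO3, CH2Cl2, 0 °C
Reagents that add atoms: mCPBA (3-chloroperoxybenzoic acid), OOC(=O)c1cccc(Cl)c1
Why: Prilezhaev epoxidation should take the trisubstituted 6,7-alkene, the most electron-rich of the three, and the racemic stereocentre is destroyed in step 2.

Step 2
Reactants: 2 6,7-epoxymyrcene
Product: 3 4-methylidenehex-5-enal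
Conditions: H5IO6 (1.1 equiv), THF/Et2O, 0 °C
Reagents that add atoms: none
Why: Periodic acid hydrolyses the epoxide and cleaves the glycol (Malaprade cleavage), which should release the C1 aldehyde and acetone while the diene is untouched.

Step 3
Reactants: 3 4-methylidenehex-5-enal; 4 (triphenylphosphoranylidene)acetaldehyde
Product: 5 (2E)-6-methylideneocta-2,7-dienal
Conditions: toluene, 60 °C
Reagents that add atoms: none
Why: Wittig olefination with the stabilised formyl ylide should add C10 and C14 as the (E)-enal.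

Step 4
Reactants: 5 (2E)-6-methylideneocta-2,7-dienal
Product: 6 (2Z)-2-iodo-6-methylideneocta-2,7-dienal
Conditions: iodine (1.5 equiv), K2CO3, DMAP (20 mol %), THF/H2O (1:1), 20 °C
Reagents that add atoms: iodine, [I][I]
Why: Amine-catalysed α-iodination of the enal (conjugate addition of DMAP, iodination of the enolate, elimination) should give the thermodynamically preferred (Z)-2-iodoenal, in which iodine is cis to the C2 chain.

Step 5
Reactants: 6 (2Z)-2-iodo-6-methylideneocta-2,7-dienal
Product: 7 (2Z)-2-iodo-6-methylideneocta-2,7-dien-1-ol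
Conditions: NaBH4, CeCl3·7H2O, MeOH, −20 °C
Reagents that add atoms: none
Why: Luche 1,2-reduction should reduce only the aldehyde and leave the alkenyl iodide and the alkene geometry intact.

Step 6
Reactants: 7 (2Z)-2-iodo-6-methylideneocta-2,7-dien-1-ol
Product: 8 tert-butyl{[(2Z)-2-iodo-6-methylideneocta-2,7-dien-1-yl]oxy}diphenylsilane
Conditions: TBDPSCl, imidazole, CH2Cl2, 20 °C
Reagents that add atoms: tert-butyl(chloro)diphenylsilane (TBDPSCl), CC(C)(C)[Si](Cl)(c1ccccc1)c1ccccc1
Why: Standard silylation protects the C14 alcohol as a TBDPS ether that survives the Lewis acid of step 9 and is later removed together with the silylethyl ester.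

Step 7
Reactants: 8 silyl ether of the iodo alcohol; 9 (2E)-3-(4,4,5,5-tetramethyl-1,3,2-dioxaborolan-2-yl)prop-2-en-1-ol
Product: 10 (2E,4E)-4-{[tert-butyl(diphenyl)silyl]oxymethyl}-8-methylidenedeca-2,4,9-trien-1-ol
Conditions: PdCl2(dppf) (5 mol %), K3PO4, THF/H2O, 50 °C
Reagents that add atoms: none
Why: Suzuki–Miyaura coupling proceeds with retention at both alkenyl partners, so C9 arrives cis to C2 on the C1=C10 alkene and the new allylic alcohol alkene is (E).

Step 8
Reactants: 10 dienol
Product: 11 [(2R,3R)-3-[(2Z)-1-{[tert-butyl(diphenyl)silyl]oxy}-6-methylideneocta-2,7-dien-2-yl]oxiran-2-yl]methanol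
Conditions: Ti(OiPr)4 (10 mol %), D-(−)-diethyl tartrate (12 mol %), tBuOOH, 4 Å molecular sieves, CH2Cl2, −20 °C
Reagents that add atoms: tert-butyl hydroperoxide, CC(C)(C)OO
Why: Sharpless asymmetric epoxidation acts only on the allylic alcohol alkene and with D-(−)-diethyl tartrate should give the (2R,3R)-epoxy alcohol (C8 R, C9 R).

Step 9
Reactants: 11 epoxy alcohol
Product: 12 (2R,3S,4Z)-4-{[tert-butyl(diphenyl)silyl]oxymethyl}-3-methoxy-8-methylidenedeca-4,9-diene-1,2-diol
Conditions: MeOH (10 equiv), BF3·OEt2 (10 mol %), CH2Cl2, −30 °C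
Reagents that add atoms: methanol, CO
Why: Lewis-acid-catalysed methanolysis of the vinyl epoxide occurs at the allylic carbon C9 by SN2 opening with inversion, which should set the (9S)-methoxy centre.

Step 10
Reactants: 12 methoxy diol
Product: 13 (2S,3Z)-3-{[tert-butyl(diphenyl)silyl]oxymethyl}-2-methoxy-7-methylidenenona-3,8-dienal
Conditions: NaIO4, THF/pH 7 buffer, 0 °C; crude product used at once
Reagents that add atoms: none
Why: Periodate glycol cleavage removes the extra carbon as formaldehyde and unveils the C8 aldehyde next to the methoxy centre, used crude because C9 is epimerisable.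

Step 11
Reactants: 14 2-(trimethylsilyl)ethanol; 15 acryloyl chloride
Product: 16 2-(trimethylsilyl)ethyl prop-2-enoate
Conditions: Et3N, CH2Cl2, 0 °C
Reagents that add atoms: none
Why: Acylation of the alcohol by the acid chloride (Schotten–Baumann-type esterification) gives the fluoride-cleavable ester.

Step 12
Reactants: 16 2-(trimethylsilyl)ethyl prop-2-enoate (excess); 17 acrolein
Product: 18 2-(trimethylsilyl)ethyl 3-hydroxy-2-methylidenepent-4-enoate (racemic)
Conditions: DABCO (20 mol %), 1,4-dioxane/H2O, 20 °C, slow addition of 17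
Reagents that add atoms: none
Why: Morita–Baylis–Hillman reaction; the acrylate is used in excess and acrolein is added slowly so that the DABCO-derived acrylate enolate is trapped by the aldehyde.

Step 13
Reactants: 18 Morita–Baylis–Hillman alcohol
Product: 19 2-(trimethylsilyl)ethyl (2Z)-2-(bromomethyl)penta-2,4-dienoate
Conditions: PBr3 (0.4 equiv), Et2O, −10 °C
Reagents that add atoms: phosphorus tribromide, BrP(Br)Br
Why: Bromination with allylic transposition (SN2') should give the conjugated (Z)-2-(bromomethyl)dienoate, and either allylic isomer would lead to the same pentadienylindium.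

Step 14
Reactants: 13 α-methoxy aldehyde; 19 dienyl bromide
Product: 21 2-(trimethylsilyl)ethyl (3R,4S,5S,6Z)-6-{[tert-butyl(diphenyl)silyl]oxymethyl}-3-ethenyl-4-hydroxy-5-methoxy-2,10-dimethylidenedodeca-6,11-dienoate, via allylindium dibromide 20 (not isolated)
Conditions: In powder (1.5 equiv), THF/H2O (1:1), 20 °C
Reagents that add atoms: none
Why: Indium-mediated Barbier allylation in water: the allylindium adds through its γ-carbon (C7) in a closed chair transition state, the (Z)-reagent gives the 7,8-syn relationship, and chelation of indium by the aldehyde oxygen and the C9 methoxy group should direct attack to the face that gives the 8,9-syn (7R,8S,9S) triad.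

Step 15
Reactants: 21 Barbier adduct
Product: 22 2-(trimethylsilyl)ethyl 2-[(1R,2Z,7Z,9S,10S)-8-{[tert-butyl(diphenyl)silyl]oxymethyl}-10-hydroxy-9-methoxy-4-methylidenecyclodeca-2,7-dien-1-yl]prop-2-enoate
Conditions: second-generation Hoveyda–Grubbs catalyst RuCl2(H2IMes)(=CH-C6H4-2-OiPr) (10 mol %), CH2Cl2 (1 mM), 40 °C
Reagents that add atoms: none
Why: Ring-closing metathesis joins the two monosubstituted alkenes (the 1,1-disubstituted and trisubstituted alkenes are spectators) and should close the ten-membered ring as the less strained cis C5=C6 alkene; it is run before acylation because a C8 methacrylate would divert the C7 vinyl group into a six-membered lactone.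

Step 16
Reactants: 22 macrocyclic alcohol; 23 methacrylic anhydride
Product: 24 2-(trimethylsilyl)ethyl 2-[(1R,2Z,7Z,9S,10S)-8-{[tert-butyl(diphenyl)silyl]oxymethyl}-9-methoxy-4-methylidene-10-[(2-methylprop-2-enoyl)oxy]cyclodeca-2,7-dien-1-yl]prop-2-enoate
Conditions: DMAP, Et3N, CH2Cl2, 0 → 20 °C
Reagents that add atoms: none
Why: DMAP-catalysed acylation of the C8 hydroxyl should outrun lactonisation onto the neighbouring ester.

Step 17
Reactants: 24 macrocyclic methacrylate
Product: 25 2-[(1R,2Z,7Z,9S,10S)-8-(hydroxymethyl)-9-methoxy-4-methylidene-10-[(2-methylprop-2-enoyl)oxy]cyclodeca-2,7-dien-1-yl]prop-2-enoic acid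
Conditions: Bu4NF/AcOH (1:1, 4 equiv), THF, 0 → 20 °C
Reagents that add atoms: none
Why: Fluoride cleaves the 2-(trimethylsilyl)ethyl ester by β-elimination and the TBDPS ether by desilylation in one operation, with acetic acid buffering the alkoxide.

Step 18
Reactants: 25 hydroxy acid
Product: 26 2-[(1R,2Z,7E,9S,10S)-8-formyl-9-methoxy-4-methylidene-10-[(2-methylprop-2-enoyl)oxy]cyclodeca-2,7-dien-1-yl]prop-2-enoic acid
Conditions: Dess–Martin periodinane (1.2 equiv), CH2Cl2, 0 °C
Reagents that add atoms: none
Why: Dess–Martin oxidation of the primary allylic alcohol should give the C14 enal with the thermodynamically preferred geometry retained.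

Step 19
Reactants: 26 enal diene acid
Product: 28 target lactone, via trifluoroacetate 27 (not isolated)
Conditions: Pd(OCOCF3)2 (10 mol %), p-benzoquinone (2 equiv), LiOCOCF3 (2 equiv), CF3CO2H (1.5 equiv), acetone, 20 °C; then MeOH/aq. NaHCO3, 0 °C
Reagents that add atoms: trifluoroacetic acid (as trifluoroacetate; one oxygen stays on C15), OC(=O)C(F)(F)F
Why: Divalent palladium activates the s-trans diene C15=C4–C5=C6, the C12 carboxylate adds to C6 and leaves a (π-allyl)palladium over C5–C4–C15 that is opened by trifluoroacetate at the unhindered terminus C15, benzoquinone returns zerovalent palladium to the divalent state, and the labile primary trifluoroacetate is cleaved by the bicarbonate work-up. The closest known reaction type is the palladium-catalysed intramolecular 1,4-acyloxylation (oxylactonisation) of conjugated dienes that carry a tethered carboxylic acid. The γ-lactone closes by 5-exo-trig attack of oxygen on C6. C6 is controlled by C7: allylic 1,3-strain holds H7 in the plane of the cis C5=C6 alkene, so the acrylic acid can reach only the C6 face that makes H6 trans to H7 (6R), whichever face palladium occupies. The C4=C5 geometry follows from the diene, whose cis C7 substituent forbids the s-cis conformer, so the syn allyl forms and C15 ends up trans to C6. The step needs 1,4- over 1,2-regioselectivity (secured by attack at the primary C15 terminus) and chemoselectivity over the three electron-poor alkenes and over Diels–Alder capture of benzoquinone (blocked because the diene cannot become s-cis).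

Compound list
1 | myrcene (7-methyl-3-methylideneocta-1,6-diene) | CC(C)=CCCC(=C)C=C | starting material
2 | 2,2-dimethyl-3-(3-methylidenepent-4-en-1-yl)oxirane (racemic) | CC1(C)OC1CCC(=C)C=C | intermediate
3 | 4-methylidenehex-5-enal | O=CCCC(=C)C=C | intermediate
4 | (triphenylphosphoranylidene)acetaldehyde | O=CC=P(c1ccccc1)(c1ccccc1)c1ccccc1 | starting material
5 | (2E)-6-methylideneocta-2,7-dienal | O=C/C=C/CCC(=C)C=C | intermediate
6 | (2Z)-2-iodo-6-methylideneocta-2,7-dienal | O=C/C(I)=C/CCC(=C)C=C | intermediate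
7 | (2Z)-2-iodo-6-methylideneocta-2,7-dien-1-ol | OC/C(I)=C/CCC(=C)C=C | intermediate
8 | tert-butyl{[(2Z)-2-iodo-6-methylideneocta-2,7-dien-1-yl]oxy}diphenylsilane | CC(C)(C)[Si](OC/C(I)=C/CCC(=C)C=C)(c1ccccc1)c1ccccc1 | intermediate
9 | (2E)-3-(4,4,5,5-tetramethyl-1,3,2-dioxaborolan-2-yl)prop-2-en-1-ol | OC/C=C/B1OC(C)(C)C(C)(C)O1 | starting material
10 | (2E,4E)-4-{[tert-butyl(diphenyl)silyl]oxymethyl}-8-methylidenedeca-2,4,9-trien-1-ol | OC/C=C/C(CO[Si](c1ccccc1)(c1ccccc1)C(C)(C)C)=C\CCC(=C)C=C | intermediate
11 | [(2R,3R)-3-[(2Z)-1-{[tert-butyl(diphenyl)silyl]oxy}-6-methylideneocta-2,7-dien-2-yl]oxiran-2-yl]methanol | OC[C@H]1O[C@@H]1/C(CO[Si](c1ccccc1)(c1ccccc1)C(C)(C)C)=C\CCC(=C)C=C | intermediate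
12 | (2R,3S,4Z)-4-{[tert-butyl(diphenyl)silyl]oxymethyl}-3-methoxy-8-methylidenedeca-4,9-diene-1,2-diol | OC[C@@H](O)[C@@H](OC)/C(CO[Si](c1ccccc1)(c1ccccc1)C(C)(C)C)=C\CCC(=C)C=C | intermediate
13 | (2S,3Z)-3-{[tert-butyl(diphenyl)silyl]oxymethyl}-2-methoxy-7-methylidenenona-3,8-dienal | O=C[C@@H](OC)/C(CO[Si](c1ccccc1)(c1ccccc1)C(C)(C)C)=C\CCC(=C)C=C | intermediate
14 | 2-(trimethylsilyl)ethanol | C[Si](C)(C)CCO | starting material
15 | acryloyl chloride | C=CC(=O)Cl | starting material
16 | 2-(trimethylsilyl)ethyl prop-2-enoate | C=CC(=O)OCC[Si](C)(C)C | intermediate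
17 | acrolein (prop-2-enal) | C=CC=O | starting material
18 | 2-(trimethylsilyl)ethyl 3-hydroxy-2-methylidenepent-4-enoate (racemic) | C=CC(O)C(=C)C(=O)OCC[Si](C)(C)C | intermediate
19 | 2-(trimethylsilyl)ethyl (2Z)-2-(bromomethyl)penta-2,4-dienoate | C=C/C=C(\CBr)C(=O)OCC[Si](C)(C)C | intermediate
20 | allylindium reagent from 19, drawn as the dibromide (formal; not isolated) | C=C/C=C(\C[In](Br)Br)C(=O)OCC[Si](C)(C)C | intermediate
21 | 2-(trimethylsilyl)ethyl (3R,4S,5S,6Z)-6-{[tert-butyl(diphenyl)silyl]oxymethyl}-3-ethenyl-4-hydroxy-5-methoxy-2,10-dimethylidenedodeca-6,11-dienoate | C=C(C(=O)OCC[Si](C)(C)C)[C@@H](C=C)[C@H](O)[C@@H](OC)/C(CO[Si](c1ccccc1)(c1ccccc1)C(C)(C)C)=C\CCC(=C)C=C | intermediate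
22 | 2-(trimethylsilyl)ethyl 2-[(1R,2Z,7Z,9S,10S)-8-{[tert-butyl(diphenyl)silyl]oxymethyl}-10-hydroxy-9-methoxy-4-methylidenecyclodeca-2,7-dien-1-yl]prop-2-enoate | C=C(C(=O)OCC[Si](C)(C)C)[C@H]1/C=C\C(=C)CC/C=C(/CO[Si](c2ccccc2)(c2ccccc2)C(C)(C)C)[C@H](OC)[C@H]1O | intermediate
23 | methacrylic anhydride | C=C(C)C(=O)OC(=O)C(C)=C | starting material
24 | 2-(trimethylsilyl)ethyl 2-[(1R,2Z,7Z,9S,10S)-8-{[tert-butyl(diphenyl)silyl]oxymethyl}-9-methoxy-4-methylidene-10-[(2-methylprop-2-enoyl)oxy]cyclodeca-2,7-dien-1-yl]prop-2-enoate | C=C(C(=O)OCC[Si](C)(C)C)[C@H]1/C=C\C(=C)CC/C=C(/CO[Si](c2ccccc2)(c2ccccc2)C(C)(C)C)[C@H](OC)[C@H]1OC(=O)C(C)=C | intermediate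
25 | 2-[(1R,2Z,7Z,9S,10S)-8-(hydroxymethyl)-9-methoxy-4-methylidene-10-[(2-methylprop-2-enoyl)oxy]cyclodeca-2,7-dien-1-yl]prop-2-enoic acid | C=C(C(=O)O)[C@H]1/C=C\C(=C)CC/C=C(/CO)[C@H](OC)[C@H]1OC(=O)C(C)=C | intermediate
26 | 2-[(1R,2Z,7E,9S,10S)-8-formyl-9-methoxy-4-methylidene-10-[(2-methylprop-2-enoyl)oxy]cyclodeca-2,7-dien-1-yl]prop-2-enoic acid | C=C(C(=O)O)[C@H]1/C=C\C(=C)CC/C=C(/C=O)[C@H](OC)[C@H]1OC(=O)C(C)=C | intermediate
27 | 15-O-trifluoroacetate of the target (not isolated) | C=C(C)C(=O)O[C@H]1[C@H]2C(=C)C(=O)O[C@@H]2/C=C(/COC(=O)C(F)(F)F)CC/C=C(/C=O)[C@@H]1OC | intermediate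
28 | (1(10)E,4E,6R,7S,8S,9S)-15-hydroxy-9-methoxy-8-(2-methylprop-2-enoyloxy)-14-oxogermacra-1(10),4,11(13)-trien-12,6-olide (both ring alkenes cis within the ring) | C=C(C)C(=O)O[C@H]1[C@H]2C(=C)C(=O)O[C@@H]2/C=C(/CO)CC/C=C(/C=O)[C@@H]1OC | target

Total step count: 19. Longest linear sequence: 16 steps (steps 1–10, then 14–19).

Steps most likely to fail

1. Step 19 (key step). The carboxylate may add to the wrong face of C6 and give the cis-fused lactone, the external carboxylate may open the allyl at C5 instead of C15, or the acid may trigger proton-initiated lactonisation without oxidation. The fallback avoids palladium and sets out from 26. Iodolactonisation (iodine, NaHCO3, MeCN/H2O, 0 °C, dark) should close the same O–C6 bond under the same tether control and, after allylic equilibration of the iodide to the primary position, give the 15-iodo lactone F1. Silver-assisted solvolysis of the primary allylic iodide (AgOCOCF3, acetone/H2O, 20 °C) should then come back to the route at 28.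

2. Step 15 (ring closure). The catalyst may load on the diene terminus rather than on the hindered C7 vinyl group, so that a sluggish conjugated carbene forms and the chain oligomerises faster than it cyclises. The fallback is a relay ring-closing metathesis and sets out from 4, 16 and 13. Wittig reaction of commercial hex-5-enal with 4 gives (2E)-octa-2,7-dienal F2. Morita–Baylis–Hillman reaction of F2 with 16 gives the allylic alcohol F3, and PBr3 converts it into the relay bromide F4. The indium Barbier reaction of F4 with 13 gives the relay alcohol F5. On F5 the ruthenium carbene loads on the unhindered terminal alkene of the relay chain, expels cyclopentene, is thereby placed on C6 and closes onto the diene terminus, which comes back to the route at 22.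

3. Step 14 (Barbier union). Addition through an open, non-chelated transition state may erode the 8,9-syn relationship and with it the absolute sense at C7 and C8. The fallback replaces substrate control by catalyst control and sets out from 19. Borylation (B2pin2, KOAc, PdCl2(dppf) cat., DMSO, 20 °C) gives the allylboronate F6. Allylboration of 13 with F6 under a chiral BINOL-derived phosphoric acid, whose enantiomer is chosen to select the aldehyde face, keeps γ-attack and the 7,8-syn relationship through its closed chair and comes back to the route at 21.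

Further compounds
F1 | step 19 | (1(10)E,4E,6R,7S,8S,9S)-15-iodo-9-methoxy-8-(2-methylprop-2-enoyloxy)-14-oxogermacra-1(10),4,11(13)-trien-12,6-olide | C=C(C)C(=O)O[C@H]1[C@H]2C(=C)C(=O)O[C@@H]2/C=C(/CI)CC/C=C(/C=O)[C@@H]1OC
F2 | step 15 | (2E)-octa-2,7-dienal | O=C/C=C/CCCC=C
F3 | step 15 | 2-(trimethylsilyl)ethyl (4E)-3-hydroxy-2-methylidenedeca-4,9-dienoate (racemic) | C=CCCC/C=C/C(O)C(=C)C(=O)OCC[Si](C)(C)C
F4 | step 15 | 2-(trimethylsilyl)ethyl (2Z,4E)-2-(bromomethyl)deca-2,4,9-trienoate | C=CCCC/C=C/C=C(\CBr)C(=O)OCC[Si](C)(C)C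
F5 | step 15 | 2-(trimethylsilyl)ethyl (3R,4S,5S,6Z)-6-{[tert-butyl(diphenyl)silyl]oxymethyl}-3-[(1E)-hepta-1,6-dien-1-yl]-4-hydroxy-5-methoxy-2,10-dimethylidenedodeca-6,11-dienoate | C=C(C(=O)OCC[Si](C)(C)C)[C@@H](/C=C/CCCC=C)[C@H](O)[C@@H](OC)/C(CO[Si](c1ccccc1)(c1ccccc1)C(C)(C)C)=C\CCC(=C)C=C
F6 | step 14 | 2-(trimethylsilyl)ethyl (2E)-2-[(4,4,5,5-tetramethyl-1,3,2-dioxaborolan-2-yl)methyl]penta-2,4-dienoate | C=C/C=C(\CB1OC(C)(C)C(C)(C)O1)C(=O)OCC[Si](C)(C)C
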